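Count the reagent. We follow the red flask to 40 min, with ochre as the earlier run.

| flask | left-handed substrate | right-handed substrate | reagent | free catalyst | remark | time |
|---|---|---|---|---|---|---|
| red | 0.050 M | 0.050 M | 0.050 M | 0.17 mM | the very flask that is asked about, followed so far |  |
| ochre | 0.050 M | 0.050 M | 0.050 M | 0.11 mM | run made earlier |  |
| flask | 0.050 M | 0.050 M | 0.0500 M | 0.17 mM |  | 40 min |

| run | time / min | left-handed substrate / % | right-handed substrate / % |
|---|---|---|---|
| red | 0.667 | 38.1 | 49.5 |
| red | 2.00 | 26.9 | 48.4 |
| red | 4.00 | 21.4 | 44.4 |
| red | 6.00 | 19.3 | 42.4 |
| red | 8.00 | 17.4 | 39.7 |
| ochre | 4.00 | 25.3 | 45.7 |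
| ochre | 10.0 | 20.3 | 40.8 |
| ochre | 20.0 | 20.4 | 33.7 |
| ochre | 30.0 | 22.9 | 28.4 |
| ochre | 40.0 | 23.4 | 26.7 |

(scatter of a reading: 0.5 percentage points)

- free catalyst is single-handed; left-handed substrate and right-handed substrate are mirror images of each other, charged as a racemate, each of them at the stated concentration
- an excess is the difference of the two amounts in percent of their sum
- an excess is below zero if the other one leads

- part of the left-handed substrate and right-handed substrate charged together that has reacted at 40 min
- excess of left-handed product over right-handed product in the product at 40 min
- excess of right-handed substrate over left-handed substrate among what is left of the two at 40 min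

Start with the main step by itself: reagent and free catalyst turn left-handed substrate into left-handed product, one reagent for each substrate. Reagent charged over both substrates charged is 50.0%, and we call this the reagent budget. Reagent is less than the two substrates together, so it is the limiting reagent. On this step we count conversion at the budget, a purely left-handed product and a purely right-handed rest.

Now add the interconversion of the substrates. In ochre, left-handed substrate rises from 20.3% at 10.0 min to 23.4% at 40.0 min, while right-handed substrate falls from 40.8% to 26.7%. This spends no reagent, so the budget stands. Ochre's readings give 49.9% reacted at 40.0 min, against its budget of 50.0%. The rest is no longer pure: ochre reads a right-handed excess of 6.59%. The red flask has more catalyst, and at 4.00 min it reads 21.4% of left-handed substrate, less than the 25.3% of ochre at 4.00 min, so we expect its excess below that reading.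

Last comes the small correction, direct attack on right-handed substrate. At 0.667 min the readings of the red flask show a loss of 0.5 percentage points of right-handed substrate and 12.4% of both together. That is a right-handed share of 4.03%, read from a loss no larger than the scatter. It draws on the same budget, so we keep conversion at the budget and count a product excess of 91.9%.

The forecast gives 50%, 90% and 2%, on the ground that “reagent sets the final conversion”. Its product excess is lower than ours.

The red flask gives 49.9%, 89.4% and 4.61%, each within the forecast's tolerance.

    reagent + free catalyst + left-handed substrate → free catalyst + left-handed product (k = 948 M⁻² s⁻¹)
    reagent + free catalyst + right-handed substrate → free catalyst + right-handed product (k = 31.7 M⁻² s⁻¹)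
    left-handed substrate ⇌ right-handed substrate (k = 7.33 × 10⁻⁴ s⁻¹)
    2 free catalyst → spent catalyst (k = 1.40 M⁻¹ s⁻¹)

In the red flask, reagent stands at 0.27% of its charge at 40 min, less than the 52% of right-handed substrate left. The budget times the reagent gone is 49.9%. One more flask, charged with 0.030 M of reagent and otherwise the same, has a budget of 30.0%. It gives 30.0% reacted and a product excess of 91.6%, with 34.4% left-handed and 35.6% right-handed substrate at 40 min.

The numbers in the tables are simulated with constants of no real substance, noise included.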